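The ring is cut at the C2–C3 bond (shikimate numbering), where the vinylic carbon C2 of the C1=C2 enoate meets the oxygen-bearing allylic carbon C3 of the cyclohexene ring. A C2 vinyl-metal nucleophile attacking a C3 aldehyde forms this bond, the six-membered ring and the C3 carbinol stereocentre in one Nozaki–Hiyama–Kishi cyclisation. The precursor is an acyclic methyl (E)-3-(triflyloxy)acrylate whose C1 carries, through the C6 methylene, a D-threose-type trans acetonide aldehyde. C4 and C5 come from D-threitol, and therefore from the D-tartrate pool. After ring closure the three oxygens are esterified in the order O3, O5, O4.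

Key step: step 8

Assumption: ring atoms are numbered as in shikimic acid (C1 bears CO2Me, C6 is the methylene), and (−)-2,3-O-isopropylidene-D-threitol, the reduced acetonide of diethyl D-tartrate, is taken as a purchased starting material.

Step 1
Reactants: 1 (−)-2,3-O-isopropylidene-D-threitol
Product: 3 [(4R,5R)-5-{[(tert-butyldimethylsilyl)oxy]methyl}-2,2-dimethyl-1,3-dioxolan-4-yl]methanol, via monosodium alkoxide 2 (not isolated)
Conditions: NaH (1.0 equiv), THF, 0 °C to rt; then TBSCl (1.0 equiv), rt
Reagents that add atoms: tert-butyldimethylsilyl chloride, CC(C)(C)[Si](C)(C)Cl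
Why: Monosilylation of a C2-symmetric diol through its monosodium alkoxide: the two hydroxyls are homotopic, the poorly soluble monoalkoxide 2 is silylated faster than it is deprotonated again, and no stereocentre is touched.

Step 2
Reactants: 3 mono-TBS alcohol; 4 methyl (triphenylphosphoranylidene)acetate
Product: 6 methyl (E)-3-[(4R,5R)-5-{[(tert-butyldimethylsilyl)oxy]methyl}-2,2-dimethyl-1,3-dioxolan-4-yl]prop-2-enoate, via threose aldehyde 5 (not isolated)
Conditions: Dess–Martin periodinane, CH2Cl2, rt; then 4 (2 equiv), rt
Reagents that add atoms: methyl (triphenylphosphoranylidene)acetate, COC(=O)C=P(c1ccccc1)(c1ccccc1)c1ccccc1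
Why: Dess–Martin oxidation followed in the same flask by Wittig olefination with the stabilised ylide traps the α-alkoxy aldehyde 5 before it can epimerise; the alkene geometry is of no consequence because the double bond is saturated in step 3.

Step 3
Reactants: 6 enoate
Product: 7 methyl 3-[(4R,5R)-5-{[(tert-butyldimethylsilyl)oxy]methyl}-2,2-dimethyl-1,3-dioxolan-4-yl]propanoate
Conditions: H2 (1 atm), 10% Pd/C, EtOAc, rt
Reagents that add atoms: none
Why: Heterogeneous catalytic hydrogenation of the conjugated alkene under neutral conditions, to which silyl ether, acetonide, ester and both stereocentres are inert.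

Step 4
Reactants: 7 saturated ester
Product: 9 methyl 2-formyl-3-[(4R,5R)-5-{[(tert-butyldimethylsilyl)oxy]methyl}-2,2-dimethyl-1,3-dioxolan-4-yl]propanoate (epimers at the formyl-bearing carbon, in equilibrium with the enol), via lithium ester enolate 8 (not isolated)
Conditions: LiN(iPr)2 (LDA, 1.1 equiv), THF, −78 °C; HCO2Me (3 equiv), −78 to 0 °C; AcOH quench
Reagents that add atoms: methyl formate, COC=O
Why: Crossed Claisen condensation (α-formylation): enolate 8 attacks the non-enolisable methyl formate and the product is held as its lithium enolate until the quench, which suppresses self-condensation; this adds the carbon that becomes C2.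

Step 5
Reactants: 9 α-formyl ester
Product: 10 methyl (E)-2-{[(4R,5R)-5-{[(tert-butyldimethylsilyl)oxy]methyl}-2,2-dimethyl-1,3-dioxolan-4-yl]methyl}-3-(triflyloxy)prop-2-enoate
Conditions: Tf2O (1.3 equiv), aq. Me4NOH, toluene, 0–5 °C, vigorous stirring
Reagents that add atoms: trifluoromethanesulfonic anhydride, O=S(=O)(OS(=O)(=O)C(F)(F)F)C(F)(F)F
Why: O-Sulfonylation of a 1,3-dicarbonyl enolate under non-chelating biphasic conditions: with the tetramethylammonium counter-ion the enolate takes the extended form with the oxido group anti to the ester carbonyl, so triflation should give the (E) isomer (OTf trans to CO2Me, cis to the C6 methylene) that ring closure requires.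

Step 6
Reactants: 10 silyl ether enol triflate
Product: 11 methyl (E)-2-{[(4R,5R)-5-(hydroxymethyl)-2,2-dimethyl-1,3-dioxolan-4-yl]methyl}-3-(triflyloxy)prop-2-enoate
Conditions: HF·pyridine, pyridine, THF, 0 °C to rt
Reagents that add atoms: none
Why: Fluoride-mediated desilylation of a primary TBS ether under buffered, weakly acidic conditions, chosen over basic fluoride sources so that the electrophilic β-triflyloxy acrylate and the acetonide survive.

Step 7
Reactants: 11 primary alcohol
Product: 12 methyl (E)-2-{[(4R,5S)-5-formyl-2,2-dimethyl-1,3-dioxolan-4-yl]methyl}-3-(triflyloxy)prop-2-enoate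
Conditions: Dess–Martin periodinane, pyridine, CH2Cl2, 0 °C to rt; used crude
Reagents that add atoms: none
Why: Dess–Martin oxidation of the primary alcohol under buffered non-basic conditions that tolerate the enol triflate; the trans acetonide is the thermodynamically preferred arrangement, so the C4 centre next to the aldehyde is not at risk.

Step 8
Reactants: 12 enol triflate aldehyde
Product: 14 methyl 4,5-O-isopropylidene-shikimate, via vinylchromium intermediate 13 (not isolated)
Conditions: CrCl2 (8 equiv), NiCl2 (5 mol %), degassed DMF, rt, slow addition of 12 to 0.005 M; then aq. NH4Cl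
Reagents that add atoms: none
Why: CrCl2 reduces NiCl2 to zerovalent nickel, which inserts into the C2–O bond of the enol triflate with retention of geometry, and transmetalation to trivalent chromium gives vinylchromium 13, which adds to the aldehyde carbonyl. The closest known reaction type is the intramolecular Nozaki–Hiyama–Kishi coupling of alkenyl triflates with aldehydes. The cyclohexene ring closes in the 6-exo-trig mode, C2 attacking C3 with the carbonyl oxygen outside the ring, and the (E) geometry is what places the metal on the same side of the alkene as C6. The new C3 stereocentre is controlled by the adjacent C4 centre: in the half-chair fused trans to the dioxolane the forming C2–C3 bond lies anti to the C4–O bond, and a Felkin-type arrangement with the carbonyl oxygen pseudo-axial (attack on the Re face of the aldehyde) leads to the 3,4-cis carbinol of shikimate. The step needs chemoselectivity for the aldehyde over the ester and the acetal, which the low basicity of organochromium reagents provides, and facial selectivity at C3, which rests on the conformational lock of the trans acetonide; high dilution suppresses intermolecular coupling.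

Step 9
Reactants: 14 methyl 4,5-O-isopropylidene-shikimate
Product: 15 methyl 3-O-acetyl-4,5-O-isopropylidene-shikimate
Conditions: Ac2O, pyridine, DMAP (cat.), CH2Cl2, 0 °C to rt
Reagents that add atoms: acetic anhydride, CC(=O)OC(C)=O
Why: DMAP-catalysed O-acylation of the only free hydroxyl; the C3–O bond is not broken, so the configuration set in step 8 is retained.

Step 10
Reactants: 15 acetate acetonide
Product: 16 methyl 3-O-acetylshikimate
Conditions: AcOH/H2O (4:1), 40 °C
Reagents that add atoms: none
Why: Acid-catalysed ketal hydrolysis, fast for the strained trans-fused dioxolane, in a weakly acidic aqueous medium in which ester cleavage and base-type migration of the acetyl group from O3 to O4 are slow.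

Step 11
Reactants: 16 methyl 3-O-acetylshikimate; 17 (S)-3-methylpentanoic acid
Product: 18 methyl (3R,4S,5R)-3-acetoxy-4-hydroxy-5-{[(3S)-3-methylpentanoyl]oxy}cyclohex-1-ene-1-carboxylate
Conditions: 17 (1.05 equiv), DCC, DMAP (0.1 equiv), CH2Cl2, −20 to 0 °C
Reagents that add atoms: (S)-3-methylpentanoic acid, CC[C@H](C)CC(=O)O
Why: Steglich esterification under steric control: O5 has the C6 methylene as one neighbour whereas O4 is flanked by two oxygen-bearing carbons, so a limiting amount of acid at low temperature should acylate O5; the β-stereocentre of the acid cannot epimerise.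

Step 12
Reactants: 18 4-hydroxy diester; 19 (R)-2-methylbutanoic acid
Product: 20 methyl (3R,4S,5R)-3-acetoxy-4-{[(2R)-2-methylbutanoyl]oxy}-5-{[(3S)-3-methylpentanoyl]oxy}cyclohex-1-ene-1-carboxylate (CNP0188172.1)
Conditions: 19 (2 equiv), DCC, DMAP (0.2 equiv), CH2Cl2, 0 °C to rt
Reagents that add atoms: (R)-2-methylbutanoic acid, CC[C@@H](C)C(=O)O
Why: Steglich esterification of the remaining hindered secondary hydroxyl with excess activated acid; low temperature and a catalytic amount of DMAP limit enolisation of the activated acyl group, so the α-stereocentre of the (R)-acid should be retained.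

Compound list
1 | (−)-2,3-O-isopropylidene-D-threitol, [(4R,5R)-2,2-dimethyl-1,3-dioxolane-4,5-diyl]dimethanol | OC[C@H]1OC(C)(C)O[C@@H]1CO | starting material
2 | monosodium alkoxide of 1 | [Na+].[O-]C[C@H]1OC(C)(C)O[C@@H]1CO | intermediate
3 | [(4R,5R)-5-{[(tert-butyldimethylsilyl)oxy]methyl}-2,2-dimethyl-1,3-dioxolan-4-yl]methanol | OC[C@H]1OC(C)(C)O[C@@H]1CO[Si](C)(C)C(C)(C)C | intermediate
4 | methyl (triphenylphosphoranylidene)acetate | COC(=O)C=P(c1ccccc1)(c1ccccc1)c1ccccc1 | starting material
5 | (4S,5R)-5-{[(tert-butyldimethylsilyl)oxy]methyl}-2,2-dimethyl-1,3-dioxolane-4-carbaldehyde (4-O-TBS-2,3-O-isopropylidene-D-threose) | O=C[C@H]1OC(C)(C)O[C@@H]1CO[Si](C)(C)C(C)(C)C | intermediate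
6 | methyl (E)-3-[(4R,5R)-5-{[(tert-butyldimethylsilyl)oxy]methyl}-2,2-dimethyl-1,3-dioxolan-4-yl]prop-2-enoate | COC(=O)/C=C/[C@H]1OC(C)(C)O[C@@H]1CO[Si](C)(C)C(C)(C)C | intermediate
7 | methyl 3-[(4R,5R)-5-{[(tert-butyldimethylsilyl)oxy]methyl}-2,2-dimethyl-1,3-dioxolan-4-yl]propanoate | COC(=O)CC[C@H]1OC(C)(C)O[C@@H]1CO[Si](C)(C)C(C)(C)C | intermediate
8 | lithium enolate of ester 7 (geometry not defined) | COC(O[Li])=CC[C@H]1OC(C)(C)O[C@@H]1CO[Si](C)(C)C(C)(C)C | intermediate
9 | methyl 2-formyl-3-[(4R,5R)-5-{[(tert-butyldimethylsilyl)oxy]methyl}-2,2-dimethyl-1,3-dioxolan-4-yl]propanoate (epimers at the formyl-bearing carbon, enol tautomer present) | COC(=O)C(C=O)C[C@H]1OC(C)(C)O[C@@H]1CO[Si](C)(C)C(C)(C)C | intermediate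
10 | methyl (E)-2-{[(4R,5R)-5-{[(tert-butyldimethylsilyl)oxy]methyl}-2,2-dimethyl-1,3-dioxolan-4-yl]methyl}-3-{[(trifluoromethyl)sulfonyl]oxy}prop-2-enoate | COC(=O)/C(C[C@H]1OC(C)(C)O[C@@H]1CO[Si](C)(C)C(C)(C)C)=C/OS(=O)(=O)C(F)(F)F | intermediate
11 | methyl (E)-2-{[(4R,5R)-5-(hydroxymethyl)-2,2-dimethyl-1,3-dioxolan-4-yl]methyl}-3-{[(trifluoromethyl)sulfonyl]oxy}prop-2-enoate | COC(=O)/C(C[C@H]1OC(C)(C)O[C@@H]1CO)=C/OS(=O)(=O)C(F)(F)F | intermediate
12 | methyl (E)-2-{[(4R,5S)-5-formyl-2,2-dimethyl-1,3-dioxolan-4-yl]methyl}-3-{[(trifluoromethyl)sulfonyl]oxy}prop-2-enoate (precursor of the key step) | COC(=O)/C(C[C@H]1OC(C)(C)O[C@@H]1C=O)=C/OS(=O)(=O)C(F)(F)F | intermediate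
13 | dichloro vinylchromium species of trivalent chromium at C2, metal cis to the C6 methylene | COC(=O)/C(C[C@H]1OC(C)(C)O[C@@H]1C=O)=C/[Cr](Cl)Cl | intermediate
14 | methyl 4,5-O-isopropylidene-shikimate: trans-fused acetonide, free 3-OH cis to O4 (CIP 3R,4R,5R; the C4 descriptor differs from shikimic acid only through priorities) | COC(=O)C1=C[C@@H](O)[C@H]2OC(C)(C)O[C@@H]2C1 | intermediate
15 | methyl 3-O-acetyl-4,5-O-isopropylidene-shikimate (3R,4S,5R) | COC(=O)C1=C[C@@H](OC(C)=O)[C@H]2OC(C)(C)O[C@@H]2C1 | intermediate
16 | methyl 3-O-acetylshikimate, methyl (3R,4S,5R)-3-acetoxy-4,5-dihydroxycyclohex-1-ene-1-carboxylate | O[C@@H]1CC(C(=O)OC)=C[C@@H](OC(C)=O)[C@H]1O | intermediate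
17 | (S)-3-methylpentanoic acid | CC[C@H](C)CC(=O)O | starting material
18 | methyl (3R,4S,5R)-3-acetoxy-4-hydroxy-5-{[(3S)-3-methylpentanoyl]oxy}cyclohex-1-ene-1-carboxylate | CC[C@H](C)CC(=O)O[C@@H]1CC(C(=O)OC)=C[C@@H](OC(C)=O)[C@H]1O | intermediate
19 | (R)-2-methylbutanoic acid | CC[C@@H](C)C(=O)O | starting material
20 | methyl (3R,4S,5R)-3-acetoxy-4-{[(2R)-2-methylbutanoyl]oxy}-5-{[(3S)-3-methylpentanoyl]oxy}cyclohex-1-ene-1-carboxylate | CC[C@H](C)CC(=O)O[C@@H]1CC(C(=O)OC)=C[C@@H](OC(C)=O)[C@H]1OC(=O)[C@H](C)CC | target

Total step count: 12. Longest linear sequence: 12 steps, from 1 to 20.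

Steps most likely to fail

Step 8. The process at risk is facial selection in the addition of the vinylchromium to the aldehyde. A closed transition state, in which chromium bridges C2 and the carbonyl oxygen, would favour a pseudo-equatorial oxygen and hence attack on the Si face, giving the 3,4-trans carbinol. The fallback sets out from 12 and comes back at 15. The cyclisation is run as before and the epimer, methyl 4,5-O-isopropylidene-3-epi-shikimate F1, is separated and submitted to a Mitsunobu reaction with acetic acid (PPh3, DIAD, toluene, 0 °C). Displacement of the activated allylic oxygen by acetate inverts C3 and installs the acetyl group in the same operation. Attack at the other allylic terminus is disfavoured because it would have to occur at the fully substituted, ester-bearing C1.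

Step 5. The process at risk is geometric control in the O-triflation (reaction through a chelated enolate would give the (Z) isomer), together with retro-Claisen loss of the formyl group in aqueous base. The fallback is a ring-closing metathesis that needs no defined alkene geometry; it sets out from 9 and comes back at 14.
- Aqueous formaldehyde and K2CO3 (hydroxymethylation, then loss of formate) should convert 9 into the acrylate, methyl 2-{[(4R,5R)-5-{[(tert-butyldimethylsilyl)oxy]methyl}-2,2-dimethyl-1,3-dioxolan-4-yl]methyl}prop-2-enoate F2.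
- HF·pyridine gives the alcohol, methyl 2-{[(4R,5R)-5-(hydroxymethyl)-2,2-dimethyl-1,3-dioxolan-4-yl]methyl}prop-2-enoate F3.
- Dess–Martin oxidation gives the aldehyde, methyl 2-{[(4R,5S)-5-formyl-2,2-dimethyl-1,3-dioxolan-4-yl]methyl}prop-2-enoate F4.
- CH2=CHMgBr in THF at −78 °C adds to the aldehyde in preference to the ester and gives the dienol, methyl 2-{[(4R,5R)-5-(1-hydroxyprop-2-en-1-yl)-2,2-dimethyl-1,3-dioxolan-4-yl]methyl}prop-2-enoate F5, as both carbinol epimers.
- The second-generation Hoveyda–Grubbs catalyst (toluene, 80 °C) closes the C1=C2 bond with loss of ethene and should give 14 together with methyl 4,5-O-isopropylidene-3-epi-shikimate F1. The two are separated; 14 continues in step 9 and F1 is converged on 15 by the Mitsunobu reaction described for step 8.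

Step 11. The processes at risk are discrimination between O5 and O4, and DMAP-promoted migration of the acetyl group from O3 to the neighbouring cis O4 before acylation. The fallback sets out from 14 and comes back at 18.
- Catalytic camphorsulfonic acid in acetone should move the acetonide to the cis 3,4-diol, with relief of the trans-fusion strain, giving methyl 3,4-O-isopropylidene-shikimate F6.
- Steglich esterification of its only free hydroxyl, O5, with 17 gives methyl 3,4-O-isopropylidene-5-O-[(3S)-3-methylpentanoyl]shikimate F7.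
- Aqueous AcOH removes the acetonide and gives methyl 5-O-[(3S)-3-methylpentanoyl]shikimate F8.
- MeC(OMe)3 with catalytic camphorsulfonic acid forms the cyclic orthoacetate, methyl 3,4-O-(1-methoxyethylidene)-5-O-[(3S)-3-methylpentanoyl]shikimate F9.
- Mild hydrolysis of F9 in aqueous AcOH should open it to the pseudo-axial ester, that is the O3 acetate with O4 free, which is 18.

Further compounds
F1 | step 8 | methyl 4,5-O-isopropylidene-3-epi-shikimate (3-OH trans to O4; CIP 3S,4R,5R) | COC(=O)C1=C[C@H](O)[C@H]2OC(C)(C)O[C@@H]2C1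
F2 | step 5 | methyl 2-{[(4R,5R)-5-{[(tert-butyldimethylsilyl)oxy]methyl}-2,2-dimethyl-1,3-dioxolan-4-yl]methyl}prop-2-enoate | COC(=O)C(=C)C[C@H]1OC(C)(C)O[C@@H]1CO[Si](C)(C)C(C)(C)C
F3 | step 5 | methyl 2-{[(4R,5R)-5-(hydroxymethyl)-2,2-dimethyl-1,3-dioxolan-4-yl]methyl}prop-2-enoate | COC(=O)C(=C)C[C@H]1OC(C)(C)O[C@@H]1CO
F4 | step 5 | methyl 2-{[(4R,5S)-5-formyl-2,2-dimethyl-1,3-dioxolan-4-yl]methyl}prop-2-enoate | COC(=O)C(=C)C[C@H]1OC(C)(C)O[C@@H]1C=O
F5 | step 5 | methyl 2-{[(4R,5R)-5-(1-hydroxyprop-2-en-1-yl)-2,2-dimethyl-1,3-dioxolan-4-yl]methyl}prop-2-enoate (both carbinol epimers) | COC(=O)C(=C)C[C@H]1OC(C)(C)O[C@@H]1C(O)C=C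
F6 | step 11 | methyl 3,4-O-isopropylidene-shikimate (cis-fused acetonide, free 5-OH) | O[C@@H]1CC(C(=O)OC)=C[C@H]2OC(C)(C)O[C@@H]12
F7 | step 11 | methyl 3,4-O-isopropylidene-5-O-[(3S)-3-methylpentanoyl]shikimate | CC[C@H](C)CC(=O)O[C@@H]1CC(C(=O)OC)=C[C@H]2OC(C)(C)O[C@@H]12
F8 | step 11 | methyl 5-O-[(3S)-3-methylpentanoyl]shikimate | CC[C@H](C)CC(=O)O[C@@H]1CC(C(=O)OC)=C[C@@H](O)[C@H]1O
F9 | step 11 | methyl 3,4-O-(1-methoxyethylidene)-5-O-[(3S)-3-methylpentanoyl]shikimate (epimers at the orthoester carbon) | CC[C@H](C)CC(=O)O[C@@H]1CC(C(=O)OC)=C[C@H]2OC(C)(OC)O[C@@H]12
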